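Readings and results are calculated from invented constants; the scatter is artificial.

8.60% of the substrate was gone after 25.0 s in the north-west run, and I built my estimate for dusk on that reading.

| flask | substrate | reagent | temperature | remark | time |
|---|---|---|---|---|---|
| south-west | 0.13 M | 2 equiv | 62 °C | run made earlier |  |
| north-west | 0.20 M | 2 equiv | 112 °C | run made earlier |  |
| west | 0.092 M | 1 equiv | 62 °C | run made earlier |  |
| winter | 0.092 M | 2.00 equiv | 40 °C |  | 15 min |
| dusk | 0.092 M | 2.00 equiv | 130 °C |  | 15 min |
| noon | 0.092 M | 2.00 equiv | 70 °C |  | 15 min |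
| dawn | 0.092 M | 2.00 equiv | 100 °C |  | 15 min |

- south-west (time / min: target / %, substrate / %): 0.667: 4.6, 94.6; 1.50: 7.8, 90.7; 3.00: 10.7, 84.8; 5.00: 13.9, 80.2
- north-west (time / s: target / %, substrate / %): 10.0: 5.0, 95.1; 25.0: 8.1, 91.4
- west (time / min: target / %, substrate / %): 0.417: 1.3, 95.9; 1.00: 4.1, 94.4; 2.00: 6.6, 90.9; 5.00: 9.7, 84.9

(scatter of a reading: 0.3 percentage points)

- the flask with the highest amount of target, in percent of the substrate charged ("all alike" if they lie within 1.5 percentage points) (winter / dusk / noon / dawn / all alike)
- final target, as a percentage of the substrate charged, in winter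
- final target, as a percentage of the substrate charged, in dusk
- final target, as a percentage of the substrate charged, in noon
- final target, as a percentage of the substrate charged, in dawn

- the earlier runs were read with a standard deviation of 0.3 percentage points

In the south-west run, time grew 3.33-fold between 1.50 min and 5.00 min, while the lost substrate grew 2.13-fold, nearer the root 1.83 than time itself. The west run, with half the equivalents and also a lower [substrate] of 0.092 M against 0.13 M, reached 0.487 of the squared target of south-west at equal time. So I let the square of the lost fraction c grow with time and equivalents, and I took no account of concentration.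

South-west, c squared over time: 0.00784 min⁻¹
North-west, the same: 0.0178 min⁻¹
Dusk, at an equal factor per degree: 0.0238 min⁻¹
Lost in dusk by 15 min: 59.7%
Target at the north-west selectivity of 94.2%: 56.3%

The weak link was the steady constant: a loss of 59.7% leaves 40.3% of the substrate, and I expected the rate to follow what remains of substrate and reagent. I reforged it: c squared grows as G(1 − c)(1 − c/2) at 2 equivalents, which integrates to

F(c) = 8 ln(1 − c/2) − 4 ln(1 − c) = Gt.

North-west: G = 0.0194 min⁻¹
Dusk, scaled as before from south-west: G = 0.0249 min⁻¹

I call G, F(c) over elapsed time, the square constant. Correcting c by the root of Gt/F(c), starting from the root of Gt, gave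

61.1%, 40.3%, 48.0%, 45.2%, 46.2%, 45.9%.

The swing had narrowed to 0.30 points between the last two values, so I stopped there. At the same selectivity I committed to 43.2% target in dusk. I also committed to dusk as the richest flask: it is the hottest, and the north-west run at 112 °C lost substrate faster than the south-west run at 62 °C.

The forecast said dusk, with 15.5% in winter, 50% in dusk, higher than my figure, 25% in noon and 37% in dawn, and of its figures it wrote: “I trim the hotter flasks for depletion of substrate and reagent”.

The flasks gave dusk as the richest, with 12.5% in winter, 42.0% in dusk, 27.2% in noon and 38.3% in dawn.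

    substrate ⇌ intermediate + leaving ligand (K = 3.80 × 10⁻⁴ M, k = 0.0120 min⁻¹, Ea = 90.0 kJ mol⁻¹, ΔH = −45.0 kJ mol⁻¹)
    reagent + intermediate → target (k = 9.60 M⁻¹ min⁻¹, Ea = 49.0 kJ mol⁻¹)
    target ⇌ isomer of the product (K = 2.70, k = 0.0180 min⁻¹, Ea = 106 kJ mol⁻¹, ΔH = −59.0 kJ mol⁻¹)
    (constants at 40 °C)

In dusk, substrate stood at 57.2% after 15.0 min, so the square constant read there is 0.0205 min⁻¹, above the 0.0194 min⁻¹ of the north-west run and below the 0.0249 min⁻¹ I carried. In dusk, reagent was then taking up intermediate, which stood at 0.0117%, while [leaving ligand] had reached 0.0393 M. In dawn the constant read 0.0184 min⁻¹ at 15.0 min and 0.0185 min⁻¹ at 150 min, when 17.1% of the substrate remained.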